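(The runs stem from a simulated flask with made-up constants; scatter was added.)

**The ceiling.** 16.5 % of the substrate charged is the ceiling of the ash run: overall each product takes one substrate and one reagent, and 0.330 M of reagent, less than the 2.00 M of substrate, makes reagent the limiting reagent.

| flask | substrate | reagent | free catalyst | time |
|---|---|---|---|---|
| elm | 1.00 M | 1.00 M | 0.100 M |  |
| larch | 0.600 M | 0.600 M | 0.100 M |  |
| oak | 0.500 M | 1.00 M | 0.100 M |  |
| alder | 1.00 M | 1.00 M | 0.300 M |  |
| ash | 2.00 M | 0.330 M | 0.100 M | 8.3 h |

| run | time / h | [product] / M |
|---|---|---|
| elm run | 1.7 | 0.158 |
| elm run | 3.3 | 0.309 |
| elm run | 5.0 | 0.430 |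
| elm run | 6.6 | 0.498 |
| elm run | 8.3 | 0.558 |
| larch run | 1.7 | 0.075 |
| larch run | 3.3 | 0.175 |
| larch run | 5.0 | 0.259 |
| larch run | 6.6 | 0.314 |
| larch run | 8.3 | 0.372 |
| oak run | 1.7 | 0.081 |
| oak run | 3.3 | 0.154 |
| oak run | 5.0 | 0.214 |
| oak run | 6.6 | 0.243 |
| oak run | 8.3 | 0.252 |
| alder run | 1.7 | 0.406 |
| alder run | 3.3 | 0.693 |
| alder run | 5.0 | 0.827 |
| alder run | 6.6 | 0.905 |
| alder run | 8.3 | 0.947 |

(scatter of a reading: 0.005 M)

- Overall: substrate + reagent -> product, with free catalyst as catalyst.
- Constant volume, constant temperature.
- Readings of a species count what is bound in complexes too.
- An order is taken over about fifteen percent of the charge, up and down.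

* apparent order in [substrate] of the starting rate, round the charge of the elm run (the rate where two percent of its substrate have turned into product) (one fixed amount of product, the same in the runs compared)
* apparent order in [free catalyst] of the starting rate, round the charge of the elm run (the rate where two percent of its substrate have turned into product)
* the larch run starts with 0.400 M less of substrate and of reagent than the elm run, and with no product. Compared where both hold the same amount of substrate, once fifteen percent of what the larch run was charged with has turned into product, is the larch run faster, slower or alike (within a tenth)?
* product in the ash run at 8.3 h, as a share of the substrate charged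

**Bench rule.** At the bench we would say that a stirred flask given time runs up to its limiting charge. The alder run obeys, with 0.947 M against a charge of 1.00 M in each partner. The oak run is slowing well short of it: its substrate charge is 0.500 M, yet its last readings are 0.243 M and 0.252 M, about half of that charge, with substrate and reagent both remaining.

**Turnovers asked.** So the ceiling needs a second test, the turnovers asked, n, the product at the ceiling divided by the catalyst charged, which for the ash run is 3.30. Against it we hold what earlier flasks delivered per catalyst charged. The oak run, with reagent over substrate at 2.00, was slowing at a last reading of 2.52, while the elm run, with that ratio at 1.00, had reached 5.58 and was still rising. The ash run has that ratio at 0.165, lower than in the elm run, with n below what the elm run delivered.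

**How fast.** The larch run, with the same catalyst charge as the ash run, made 0.372 M by 8.3 h, more than the ash ceiling of 0.330 M, though on 0.600 M of reagent, more than the ash run starts with. The reagent of the ash run falls as that run nears the ceiling, so its last stretch may lag, and our own reckoning is the ceiling or slightly under it.

**The check.** The forecast gave 0.9 for the order in substrate, 0.95 for the order in free catalyst, faster for the larch run at equal substrate, and 14.5 % for the ash run, 2 percentage points below our ceiling, in its words “it should nearly exhaust reagent”.

**The result.** The orders come out at 0.62 in substrate and 0.62 in free catalyst, the larch run comes out faster at equal substrate, with a rate over that of the elm run of 1.6, and the ash run gives 16.5 %, the ceiling, which is 3.30 product per catalyst charged, the n we reckoned.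

    active catalyst + substrate → catalyst-substrate complex (2.012 M⁻¹ h⁻¹)
    catalyst-substrate complex + reagent → product + active catalyst (72.00 M⁻¹ h⁻¹)
    active catalyst + reagent → spent catalyst + reagent (0.2437 M⁻¹ h⁻¹)
    free catalyst + reagent → active catalyst + reagent (1.393 M⁻¹ h⁻¹)

The step from active catalyst to spent catalyst makes no difference to the ash run at 8.3 h. The alder run is asked for nearly the same, n being 3.33, and its last reading delivers 3.16.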